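Ring B of the target is read as 2-methylcyclohex-2-enone: C9 is its carbonyl carbon, C10 its methyl-bearing α-carbon and C5 its β-carbon. One copper-catalysed, ligand-controlled three-component coupling adds an isopropenyl group to C5 (bond C4–C5) and allylates the resulting enolate at C10 (bond C10–C1), fixing both ring-fusion stereocentres in the trans sense from three commercial components; the precursor is the enone itself. The isopropenyl group is the latent C4 gem-dimethyl radical and the allyl group is C1–C3, so ring A later closes through C3–C4 by iron hydride hydrogen-atom transfer onto a C3 aldehyde, and the C9 carbonyl then brings in the C8 methyl, the 9α-hydroxyl and the butenolide arm.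

Key step: step 1

Remarks on the chemistry:
- Labdane numbering is used throughout (ring A = C1–C5 and C10; ring B = C5–C10; α is the face of H-5, β the face of the C10 methyl group).
- Step 1 is written for the phosphoramidite enantiomer that delivers the alkenyl group to the Re face of the β-carbon of 1; the sense is checked in a first run.

Step 1
Reactants: 1 2-methylcyclohex-2-en-1-one; 2 isopropenylmagnesium bromide; 3 allyl iodide
Product: 5 (2S,3S)-2-allyl-2-methyl-3-(prop-1-en-2-yl)cyclohexan-1-one, via bromomagnesium enolate 4 (not isolated)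
Conditions: Cu(O2C-C4H3S) (CuTC, 5 mol %), O,O′-(1,1′-binaphthalene-2,2′-diyl)-N,N-bis(1-phenylethyl)phosphoramidite (10 mol %; diastereomer with the axis unlike both benzylic centres, enantiomer giving the (S)-enolate 4), 2 (1.2 equiv, slow addition), Et2O, −30 °C; then 3 (3 equiv), DMPU, −30 → 0 °C; aq. NH4Cl
Reagents that add atoms: none
Why: Transmetallation of 2 to the ligated monovalent copper gives a chiral alkenylcopper species that π-complexes the enone, adds oxidatively to the β-carbon C5 (trivalent copper intermediate) and reductively eliminates to form C4–C5, leaving the regiodefined bromomagnesium enolate 4, which allyl iodide then C-alkylates at C10 in an SN2 step to form C10–C1. The closest known reaction type is the copper-catalysed asymmetric conjugate addition of Grignard and organoaluminium reagents to 2-substituted cyclohexenones with trapping of the metal enolate by an alkyl halide. No ring is closed. C5 is set by the phosphoramidite ligand (Re-face delivery), and C10 is set by the substrate, because the new isopropenyl group sits pseudo-axial beside the enolate methyl group and the iodide approaches the opposite face, so allyl ends trans to isopropenyl and methyl cis. The step needs 1,4- over 1,2-addition, secured by the copper catalyst and slow addition of 2, and C-monoalkylation at C10 only, secured by the enolate being formed solely towards C10 and by the soft iodide with DMPU.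

Step 2
Reactants: 5 (2S,3S)-2-allyl-2-methyl-3-(prop-1-en-2-yl)cyclohexan-1-one
Product: 7 (2S,3S,6R)-2-allyl-2,6-dimethyl-3-(prop-1-en-2-yl)cyclohexan-1-one, via lithium enolate 6 (not isolated)
Conditions: LDA, THF, −78 °C; MeI, −78 → 0 °C; then NaOMe (cat.), MeOH, rt
Reagents that add atoms: iodomethane, CI
Why: Kinetic enolate alkylation at C8, the only enolisable position since C10 is quaternary; the methyl group should enter and, after the methoxide equilibration, rest equatorial (α, cis to the C10 allyl group), because the axial alternative is 1,3-diaxial to the C10 methyl group.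

Step 3
Reactants: 7 (2S,3S,6R)-2-allyl-2,6-dimethyl-3-(prop-1-en-2-yl)cyclohexan-1-one
Product: 9 (2S,3S,6R)-2-(3-hydroxypropyl)-2,6-dimethyl-3-(prop-1-en-2-yl)cyclohexan-1-one, via trialkylborane 8 (not isolated)
Conditions: disiamylborane (from BH3·THF and 2-methylbut-2-ene), THF, 0 °C; then 3 M NaOH, 30% H2O2, 0 °C → rt
Reagents that add atoms: hydrogen peroxide, OO
Why: Hydroboration–oxidation: the bulky dialkylborane adds anti-Markovnikov to the monosubstituted allyl double bond much faster than to the 1,1-disubstituted, neopentyl-flanked isopropenyl group or the hindered C9 ketone (9-BBN is avoided because it does not discriminate between these two alkene classes), and alkaline peroxide turns C–B into C–OH with no stereocentre involved.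

Step 4
Reactants: 9 (2S,3S,6R)-2-(3-hydroxypropyl)-2,6-dimethyl-3-(prop-1-en-2-yl)cyclohexan-1-one
Product: 10 3-[(1S,3R,6S)-1,3-dimethyl-2-oxo-6-(prop-1-en-2-yl)cyclohexyl]propanal
Conditions: TEMPO (10 mol %), PhI(OAc)2, CH2Cl2, rt
Reagents that add atoms: none
Why: Oxoammonium-mediated (TEMPO) oxidation of the primary alcohol stops at the aldehyde under near-neutral conditions, so the isopropenyl group, the ketone and the C8 centre are untouched.

Step 5
Reactants: 10 3-[(1S,3R,6S)-1,3-dimethyl-2-oxo-6-(prop-1-en-2-yl)cyclohexyl]propanal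
Product: 11 (2R,4aS,6S,8aS)-6-hydroxy-2,5,5,8a-tetramethyloctahydronaphthalen-1(2H)-one (3β-hydroxy-8α-methyl-trans-decal-9-one)
Conditions: Fe(acac)3 (30 mol %), PhSiH3 (2.5 equiv), EtOH, 60 °C, Ar
Reagents that add atoms: none
Why: Iron hydride hydrogen-atom transfer to the isopropenyl CH2 gives the tertiary C4 radical, which closes ring A by 6-exo-trig addition to the aldehyde carbon C3 (a reductive radical olefin–carbonyl cyclisation known for alkene-tethered ketones and aldehydes), the alkoxy radical being reduced and protonated in ethanol; the chair transition state on the pre-set trans C5/C10 pair gives the trans-decalin and should place the new C3 oxygen equatorial (3β), the 3α-epimer being separable.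

Step 6
Reactants: 11 (2R,4aS,6S,8aS)-6-hydroxy-2,5,5,8a-tetramethyloctahydronaphthalen-1(2H)-one
Product: 12 (2S,4aS,6R,8aR)-1,1,4a,6-tetramethyl-5-methylidenedecahydronaphthalen-2-ol (3β-hydroxy-8α-methyl-9-methylidene-trans-decalin)
Conditions: Ph3PCH3Br, KOt-Bu (4 equiv each), toluene, 90 °C
Reagents that add atoms: methyltriphenylphosphonium bromide, C[P+](c1ccccc1)(c1ccccc1)c1ccccc1.[Br-]
Why: Wittig methylenation under the hot potassium tert-butoxide/toluene protocol used for α-quaternary ketones; the C3 hydroxyl rides through as its alkoxide, no stereocentre is created, and C8 stays equatorial because that epimer is strongly favoured under the basic conditions.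

Step 7
Reactants: 12 (2S,4aS,6R,8aR)-1,1,4a,6-tetramethyl-5-methylidenedecahydronaphthalen-2-ol
Product: 13 9α,11-epoxide of 12 (spiro-oxirane at C9 with its oxygen on the α face; 3β-hydroxyl free)
Conditions: mCPBA, NaHCO3, CH2Cl2, 0 °C
Reagents that add atoms: 3-chloroperoxybenzoic acid, OOC(=O)c1cccc(Cl)c1
Why: Prilezhaev epoxidation: the axial C10 methyl group next to C9 shields the β face of the exocyclic alkene, so oxygen is delivered from the α face and C9 is set with its oxygen α (axial).

Step 8
Reactants: 14 furan-3-ylmethanol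
Product: 15 tert-butyl(furan-3-ylmethoxy)dimethylsilane
Conditions: TBSCl, imidazole, DMF, rt
Reagents that add atoms: tert-butyldimethylsilyl chloride, CC(C)(C)[Si](C)(C)Cl
Why: Standard imidazole-mediated silylation of the primary alcohol installs the silyl group that is moved to carbon in the next step.

Step 9
Reactants: 15 tert-butyl(furan-3-ylmethoxy)dimethylsilane
Product: 17 [2-(tert-butyldimethylsilyl)furan-3-yl]methanol, via 2-lithiofuran 16 (not isolated)
Conditions: n-BuLi, HMPA, THF, −78 → 0 °C; aq. NH4Cl
Reagents that add atoms: none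
Why: Directed lithiation at furan C2 next to the silyloxymethyl group, followed by 1,4 O→C silyl migration (retro-Brook rearrangement) driven by formation of the lithium alkoxide, puts the silyl group on the carbon that becomes C16.

Step 10
Reactants: 17 [2-(tert-butyldimethylsilyl)furan-3-yl]methanol
Product: 19 tert-butyl[3-(chloromethyl)furan-2-yl]dimethylsilane, via mesylate 18 (not isolated)
Conditions: MsCl, Et3N, CH2Cl2, −20 °C; then LiCl, THF, 0 °C → rt
Reagents that add atoms: lithium chloride, [Li+].[Cl-]
Why: Mesylation and SN2 displacement by chloride proceed under non-acidic conditions, which spare the acid-labile C–Si bond of the 2-silylfuran.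

Step 11
Reactants: 13 9α,11-epoxide of 12; 19 tert-butyl[3-(chloromethyl)furan-2-yl]dimethylsilane
Product: 21 9β-{2-[2-(tert-butyldimethylsilyl)furan-3-yl]ethyl}-4,4,8α,10β-tetramethyl-trans-decalin-3β,9α-diol, via Grignard reagent 20 (not isolated)
Conditions: 19, Mg, THF, 0 °C → rt; 13, MeMgCl (1.0 equiv), THF, −40 °C; then the Grignard solution (2 equiv), CuBr·SMe2 (10 mol %), −40 → 0 °C; aq. NH4Cl
Reagents that add atoms: none
Why: Copper-catalysed SN2 opening of the 2,2-disubstituted epoxide at its unsubstituted carbon C11 by the furylmethyl Grignard reagent forms C11–C12 and frees the tertiary C9 alkoxide with its configuration untouched; the silyl group at furan C2 blocks the transposed attack through that position, and the C3 hydroxyl is masked as its magnesium alkoxide.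

Step 12
Reactants: 21 9β-{2-[2-(tert-butyldimethylsilyl)furan-3-yl]ethyl}-4,4,8α,10β-tetramethyl-trans-decalin-3β,9α-diol
Product: 24 3β,9α,15-trihydroxy-8α-methyl-labd-13-en-16,15-olide (γ-hydroxybutenolide; C15 epimers), via endoperoxide 22 (not isolated), via silyl ester 23 (not isolated)
Conditions: O2, hν (visible), tetraphenylporphyrin (cat.), CH2Cl2, −78 °C; then H2O, THF, rt
Reagents that add atoms: oxygen, O=O
Why: [4+2] cycloaddition of singlet oxygen to the furan and silyl migration from C16 to the peroxide oxygen convert the silicon-bearing carbon into the carboxyl carbon, so hydrolysis gives the α-substituted γ-hydroxybutenolide regiospecifically (the C15 centre is removed in the next step).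

Step 13
Reactants: 24 3β,9α,15-trihydroxy-8α-methyl-labd-13-en-16,15-olide
Product: 26 3β,9α-dihydroxy-8α-methyl-labd-13-en-16,15-olide, via sodium hydroxy-enoate 25 (not isolated)
Conditions: NaBH4, EtOH, 0 °C; then 1 M HCl to pH 3, 0 °C
Reagents that add atoms: none
Why: Borohydride reduces the ring-opened aldehyde form of the lactol while the carboxylate is inert, and acidification closes the (Z)-4-hydroxy-2-enoic acid to the butenolide, removing the C15 stereocentre; the conjugated lactone is not reduced at 0 °C.

Step 14
Reactants: 26 3β,9α-dihydroxy-8α-methyl-labd-13-en-16,15-olide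
Product: 27 (3S,5S,8R,9R,10S)-3-acetoxy-9-hydroxylabd-13-en-16,15-olide (CNP0117645.1)
Conditions: Ac2O, pyridine, rt
Reagents that add atoms: acetic anhydride, CC(=O)OC(C)=O
Why: Pyridine-mediated acylation acetylates only the secondary equatorial 3β-hydroxyl, with retention, because the axial tertiary 9α-hydroxyl flanked by C8 and C10 is inert under these conditions.

Compound list
1 | 2-methylcyclohex-2-en-1-one | CC1=CCCCC1=O | starting material
2 | isopropenylmagnesium bromide | CC(=C)[Mg]Br | starting material
3 | allyl iodide | C=CCI | starting material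
4 | bromomagnesium (S)-2-methyl-3-(prop-1-en-2-yl)cyclohex-1-en-1-olate (not isolated) | CC1=C(O[Mg]Br)CCC[C@H]1C(C)=C | intermediate
5 | (2S,3S)-2-allyl-2-methyl-3-(prop-1-en-2-yl)cyclohexan-1-one (allyl trans to isopropenyl) | C=CC[C@@]1(C)[C@@H](CCCC1=O)C(C)=C | intermediate
6 | lithium enolate of 5 (C8=C9; not isolated) | C=CC[C@@]1(C)[C@@H](CCC=C1O[Li])C(C)=C | intermediate
7 | (2S,3S,6R)-2-allyl-2,6-dimethyl-3-(prop-1-en-2-yl)cyclohexan-1-one | C=CC[C@@]1(C)[C@@H](CC[C@@H](C)C1=O)C(C)=C | intermediate
8 | B-alkyl-bis(3-methylbutan-2-yl)borane from 7, boron on C3 (siamyl centres undefined; not isolated) | CC(C)C(C)B(CCC[C@@]1(C)[C@@H](CC[C@@H](C)C1=O)C(C)=C)C(C)C(C)C | intermediate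
9 | (2S,3S,6R)-2-(3-hydroxypropyl)-2,6-dimethyl-3-(prop-1-en-2-yl)cyclohexan-1-one | OCCC[C@@]1(C)[C@@H](CC[C@@H](C)C1=O)C(C)=C | intermediate
10 | 3-[(1S,3R,6S)-1,3-dimethyl-2-oxo-6-(prop-1-en-2-yl)cyclohexyl]propanal | O=CCC[C@@]1(C)[C@@H](CC[C@@H](C)C1=O)C(C)=C | intermediate
11 | (2R,4aS,6S,8aS)-6-hydroxy-2,5,5,8a-tetramethyloctahydronaphthalen-1(2H)-one | O[C@H]1CC[C@@]2(C)[C@@H](CC[C@@H](C)C2=O)C1(C)C | intermediate
12 | (2S,4aS,6R,8aR)-1,1,4a,6-tetramethyl-5-methylidenedecahydronaphthalen-2-ol | O[C@H]1CC[C@@]2(C)[C@@H](CC[C@@H](C)C2=C)C1(C)C | intermediate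
13 | 9α,11-epoxide of 12 (spiro-oxirane, oxygen α) | O[C@H]1CC[C@@]2(C)[C@@H](CC[C@@H](C)[C@]23CO3)C1(C)C | intermediate
14 | furan-3-ylmethanol | OCc1ccoc1 | starting material
15 | tert-butyl(furan-3-ylmethoxy)dimethylsilane | CC(C)(C)[Si](C)(C)OCc1ccoc1 | intermediate
16 | {3-[(tert-butyldimethylsilyloxy)methyl]furan-2-yl}lithium (not isolated) | [Li]c1occc1CO[Si](C)(C)C(C)(C)C | intermediate
17 | [2-(tert-butyldimethylsilyl)furan-3-yl]methanol | OCc1ccoc1[Si](C)(C)C(C)(C)C | intermediate
18 | [2-(tert-butyldimethylsilyl)furan-3-yl]methyl methanesulfonate (not isolated) | CS(=O)(=O)OCc1ccoc1[Si](C)(C)C(C)(C)C | intermediate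
19 | tert-butyl[3-(chloromethyl)furan-2-yl]dimethylsilane | ClCc1ccoc1[Si](C)(C)C(C)(C)C | intermediate
20 | {[2-(tert-butyldimethylsilyl)furan-3-yl]methyl}magnesium chloride (not isolated) | Cl[Mg]Cc1ccoc1[Si](C)(C)C(C)(C)C | intermediate
21 | 9β-{2-[2-(tert-butyldimethylsilyl)furan-3-yl]ethyl}-4,4,8α,10β-tetramethyl-trans-decalin-3β,9α-diol | O[C@H]1CC[C@@]2(C)[C@@H](CC[C@@H](C)[C@]2(O)CCc2ccoc2[Si](C)(C)C(C)(C)C)C1(C)C | intermediate
22 | furan endoperoxide of 21 (2,3,7-trioxabicyclo[2.2.1]hept-5-ene, silyl at the bridgehead; new centres undefined; not isolated) | O[C@H]1CC[C@@]2(C)[C@@H](CC[C@@H](C)[C@]2(O)CCC2=CC3OOC2([Si](C)(C)C(C)(C)C)O3)C1(C)C | intermediate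
23 | tert-butyldimethylsilyl (Z)-4-oxobut-2-enoate carrying the decalin-ethyl chain at C2 (not isolated) | O[C@H]1CC[C@@]2(C)[C@@H](CC[C@@H](C)[C@]2(O)CC/C(=C/C=O)C(=O)O[Si](C)(C)C(C)(C)C)C1(C)C | intermediate
24 | 3β,9α,15-trihydroxy-8α-methyl-labd-13-en-16,15-olide (C15 epimers) | O[C@H]1CC[C@@]2(C)[C@@H](CC[C@@H](C)[C@]2(O)CCC2=CC(O)OC2=O)C1(C)C | intermediate
25 | sodium (Z)-4-hydroxybut-2-enoate carrying the decalin-ethyl chain at C2 (not isolated) | O[C@H]1CC[C@@]2(C)[C@@H](CC[C@@H](C)[C@]2(O)CC/C(=C/CO)C(=O)[O-])C1(C)C.[Na+] | intermediate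
26 | 3β,9α-dihydroxy-8α-methyl-labd-13-en-16,15-olide | O[C@H]1CC[C@@]2(C)[C@@H](CC[C@@H](C)[C@]2(O)CCC2=CCOC2=O)C1(C)C | intermediate
27 | (3S,5S,8R,9R,10S)-3-acetoxy-9-hydroxylabd-13-en-16,15-olide (3β-OAc, 9α-OH, 8α-methyl) | CC(=O)O[C@H]1CC[C@@]2(C)[C@@H](CC[C@@H](C)[C@]2(O)CCC2=CCOC2=O)C1(C)C | target

Total step count: 14. Longest linear sequence: 11 steps (steps 1–7 and 11–14); the furan fragment takes steps 8–10.

Steps most likely to fail

Step 1. The transfer of an alkenyl group from copper to the α-substituted enone may proceed with poor facial selectivity, and the magnesium enolate may alkylate sluggishly. The fallback sets out from 1, 2 and 3 and gives up catalyst control. A ligand-free coupling (CuBr·SMe2 10 mol %, THF, −40 °C; then 3, DMPU) is established chemistry and should give racemic 5 through the racemic enolate, that is 4 together with the bromomagnesium (R)-enolate F1. The racemate is then resolved by preparative chromatography on a chiral stationary phase (amylose tris(3,5-dimethylphenylcarbamate), supercritical CO2/MeOH), which removes the (2R,3R)-ketone F2. The route is rejoined at 5.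

Step 5. The C4 radical may add to the aldehyde with poor facial selectivity, giving both C3 epimers. The fallback sets out from 10 through the crude cyclisation mixture, that is 11 together with the 3α-alcohol F3. The mixture is oxidised (DMP, CH2Cl2) to the 3,9-dione F4. NaBH4 (0.3 equiv, EtOH, −20 °C) should then reduce only the C3 carbonyl, which is less hindered than the C9 carbonyl flanked by C8-methyl and quaternary C10. Axial hydride attack from the α face gives the equatorial 3β-alcohol, so hydride control replaces radical transition-state control. The route is rejoined at 11.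

Step 11. Wurtz homocoupling may consume the furfuryl-type halide during Grignard formation, and magnesium halide may rearrange the 2,2-disubstituted epoxide to the C9 aldehyde before the slow substitution at the neopentyl-type C11. The fallback sets out from 19 and 13 and uses a sulfone-stabilised carbanion instead of an organomagnesium reagent. Chloride 19 with PhSO2Na (DMF, rt) gives the phenyl sulfone F5. n-BuLi (THF, −78 °C) gives the lithiated sulfone F6, which opens 13 (pre-deprotonated with n-BuLi) in THF/HMPA at 0 → 40 °C without a Lewis acid, giving the γ-hydroxy sulfone F7 as C12 epimers. Reductive desulfonylation (Na/Hg, Na2HPO4, MeOH, −20 °C) returns to the route at 21.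

Further compounds
F1 | step 1 | bromomagnesium (R)-2-methyl-3-(prop-1-en-2-yl)cyclohex-1-en-1-olate (mirror image of 4) | CC1=C(O[Mg]Br)CCC[C@@H]1C(C)=C
F2 | step 1 | (2R,3R)-2-allyl-2-methyl-3-(prop-1-en-2-yl)cyclohexan-1-one (mirror image of 5) | C=CC[C@]1(C)[C@H](CCCC1=O)C(C)=C
F3 | step 5 | (2R,4aS,6R,8aS)-6-hydroxy-2,5,5,8a-tetramethyloctahydronaphthalen-1(2H)-one (3α-epimer of 11) | O[C@@H]1CC[C@@]2(C)[C@@H](CC[C@@H](C)C2=O)C1(C)C
F4 | step 5 | 4,4,8α,10β-tetramethyl-trans-decalin-3,9-dione | O=C1CC[C@@]2(C)[C@@H](CC[C@@H](C)C2=O)C1(C)C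
F5 | step 11 | tert-butyldimethyl{3-[(phenylsulfonyl)methyl]furan-2-yl}silane | CC(C)(C)[Si](C)(C)c1occc1CS(=O)(=O)c1ccccc1
F6 | step 11 | α-lithio derivative of sulfone F5 | CC(C)(C)[Si](C)(C)c1occc1C([Li])S(=O)(=O)c1ccccc1
F7 | step 11 | 12-phenylsulfonyl derivative of 21 (C12 epimers) | O[C@H]1CC[C@@]2(C)[C@@H](CC[C@@H](C)[C@]2(O)CC(c2ccoc2[Si](C)(C)C(C)(C)C)S(=O)(=O)c2ccccc2)C1(C)C
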